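**Plan**

- **Feature:** ring A, the ring that bears the carbonyl, is a resorcinol. Its C3' lies between O2' and O4', so C3' (carbon nucleophile) and O4' (oxygen nucleophile) are the two atoms on which the 2,2-dimethylpyran is fused.
- **Cuts:** first C3'–C4'' and O4'–C2'' of the pyran, giving a trihydroxychalcone and 3-methylbut-2-enal. Next the Cα=Cβ bond of the enone, and last the C3–CH2 bond of the ring B prenyl group.
- **Forward:** 4-hydroxybenzaldehyde is C-prenylated and capped as its MOM ether, and 2,4-dihydroxyacetophenone is capped at O4 only. The two halves are joined by aldol condensation and then unmasked.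
- **Rings:** rings A and B are bought. The pyran is the only ring that is built, and it closes in the last step on the free chalcone.
- **Stereochemistry:** the target has no stereocentre. The E enone comes from E1cB dehydration of the aldol under equilibrating base and is not touched afterwards.

Key step: step 6

Remark: locants follow chalcone usage, unprimed for ring B, primed for ring A and doubly primed for the pyran (O1'' = O4', C2'' = CMe2, C4'' bonded to C3').

**Step 1**
Reactants: 1 4-hydroxybenzaldehyde; 2 1-bromo-3-methylbut-2-ene (prenyl bromide)
Product: 3 4-hydroxy-3-(3-methylbut-2-en-1-yl)benzaldehyde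
Conditions: KOH (1.0 equiv), H2O, rt
Reagents that add atoms: none
Why: Ortho C-alkylation of an ambident phenoxide, in which water ties up the phenoxide oxygen by hydrogen bonding so that the soft allylic bromide is taken up in an SN2 manner at the ring carbon ortho to oxygen (para is blocked by the formyl group), and rearomatisation gives 3, which base extraction separates from the neutral O-prenyl ether.

**Step 2**
Reactants: 3 4-hydroxy-3-(3-methylbut-2-en-1-yl)benzaldehyde
Product: 4 4-(methoxymethoxy)-3-(3-methylbut-2-en-1-yl)benzaldehyde
Conditions: MOMCl (1.3 equiv), K2CO3, acetone, 0 °C to rt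
Reagents that add atoms: chloromethyl methyl ether (MOMCl), COCCl
Why: Williamson-type O-alkylation of the phenoxide with the reactive α-chloro ether gives an acetal ether that withstands the hydroxide of step 4, and neither the aldehyde nor the prenyl alkene reacts under these conditions.

**Step 3**
Reactants: 5 2,4-dihydroxyacetophenone
Product: 6 1-[2-hydroxy-4-(methoxymethoxy)phenyl]ethan-1-one
Conditions: MOMCl (1.1 equiv), K2CO3 (1.2 equiv), acetone, 0 °C to rt
Reagents that add atoms: chloromethyl methyl ether (MOMCl), COCCl
Why: Chemoselective Williamson-type O-alkylation, in which the 2-OH is locked in a hydrogen bond to the ketone and is far less acidic and nucleophilic than the free 4-OH, so one equivalent of MOMCl with a weak base caps O4 only.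

**Step 4**
Reactants: 4 4-(methoxymethoxy)-3-(3-methylbut-2-en-1-yl)benzaldehyde; 6 1-[2-hydroxy-4-(methoxymethoxy)phenyl]ethan-1-one
Product: 7 (E)-2'-hydroxy-4,4'-bis(methoxymethoxy)-3-prenylchalcone
Conditions: KOH (excess), EtOH–H2O, 0 °C to rt; then 1 M HCl to pH 5–6 at 0 °C
Reagents that add atoms: none
Why: Claisen–Schmidt crossed aldol condensation, in which only 6 can enolise and 4 is a non-enolisable aldehyde, the aldol loses water by E1cB and the reversible sequence settles on the conjugated E enone, while the MOM ethers and the prenyl group are inert to hydroxide and the strong base holds the product as the open-chain phenoxide instead of the flavanone.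

**Step 5**
Reactants: 7 (E)-2'-hydroxy-4,4'-bis(methoxymethoxy)-3-prenylchalcone
Product: 8 (E)-2',4',4-trihydroxy-3-prenylchalcone
Conditions: HCl (ca. 1 M in MeOH), MeOH, 45 °C, stopped at full conversion
Reagents that add atoms: none
Why: Acid-catalysed acetal exchange with methanol (MOM cleavage through the oxocarbenium ion) frees both phenols, and dilute acid, moderate temperature and short contact keep protonation of the prenyl alkene and chalcone–flavanone isomerisation slower than acetal cleavage.

**Step 6**
Reactants: 8 (E)-2',4',4-trihydroxy-3-prenylchalcone; 9 3-methylbut-2-enal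
Product: 11 paratocarpin B, via ortho-quinone methide 10 (not isolated)
Conditions: 9 (2 equiv, added in portions), ethylenediammonium diacetate (20 mol %), xylene (DMF cosolvent), 130 °C
Reagents that add atoms: none
Why: The diammonium salt activates 9 as a catalyst-bound iminium ion, C3' of ring A attacks its former aldehyde carbon, and loss of the amine from the benzylic adduct gives ortho-quinone methide 10, a 1-oxatriene O4'=C4'–C3'=C4''–C3''=C2''. A thermal disrotatory oxa-6π electrocyclization of 10 joins O4' to C2'', closes the six-membered pyran and restores the aromaticity of ring A. The closest known reaction type is the amine-salt-catalysed formal [3+3] annulation (Knoevenagel condensation, then oxa-6π electrocyclization) of resorcinols and 4-acylresorcinols with α,β-unsaturated aldehydes to 2H-chromenes. No stereocentre arises because C2'' carries two methyl groups, and the E enone is a spectator. The step needs C3' over C5' and O4' over O2': C3' is ortho to both oxygens and is favoured by the bond fixation imposed by the 2'-OH···O=C chelate, and since the electrocyclization is reversible, the chromene that keeps this hydrogen bond is the thermodynamic product. Ring B is a monophenol conjugated to the enone and too poor a carbon nucleophile to engage the iminium ion, and the nearly neutral buffer leaves the prenyl group and the enone alone.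

**Compound list**

1 | 4-hydroxybenzaldehyde | O=Cc1ccc(O)cc1 | starting material
2 | 1-bromo-3-methylbut-2-ene (prenyl bromide) | CC(C)=CCBr | starting material
3 | 4-hydroxy-3-(3-methylbut-2-en-1-yl)benzaldehyde | CC(C)=CCc1cc(C=O)ccc1O | intermediate
4 | 4-(methoxymethoxy)-3-(3-methylbut-2-en-1-yl)benzaldehyde | CC(C)=CCc1cc(C=O)ccc1OCOC | intermediate
5 | 1-(2,4-dihydroxyphenyl)ethan-1-one (2,4-dihydroxyacetophenone) | CC(=O)c1ccc(O)cc1O | starting material
6 | 1-[2-hydroxy-4-(methoxymethoxy)phenyl]ethan-1-one | CC(=O)c1ccc(OCOC)cc1O | intermediate
7 | (E)-1-[2-hydroxy-4-(methoxymethoxy)phenyl]-3-[4-(methoxymethoxy)-3-(3-methylbut-2-en-1-yl)phenyl]prop-2-en-1-one | CC(C)=CCc1cc(/C=C/C(=O)c2ccc(OCOC)cc2O)ccc1OCOC | intermediate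
8 | (E)-1-(2,4-dihydroxyphenyl)-3-[4-hydroxy-3-(3-methylbut-2-en-1-yl)phenyl]prop-2-en-1-one (2',4',4-trihydroxy-3-prenylchalcone) | CC(C)=CCc1cc(/C=C/C(=O)c2ccc(O)cc2O)ccc1O | intermediate
9 | 3-methylbut-2-enal | CC(C)=CC=O | starting material
10 | ortho-quinone methide of ring A: C4'=O, exocyclic C3'=C4''H–C3''H=C2''Me2 with the vinyl group cis to C4'=O, 2'-OH and E enone retained | CC(C)=C/C=C1\C(=O)C=CC(C(=O)/C=C/c2ccc(O)c(CC=C(C)C)c2)=C1O | intermediate
11 | paratocarpin B, (E)-1-(5-hydroxy-2,2-dimethyl-2H-chromen-6-yl)-3-[4-hydroxy-3-(3-methylbut-2-en-1-yl)phenyl]prop-2-en-1-one | CC(C)=CCc1cc(/C=C/C(=O)c2ccc3c(c2O)C=CC(C)(C)O3)ccc1O | target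

**Step count**

Total step count: 6.
Longest linear sequence: 5 steps (steps 1, 2, 4, 5 and 6, from 1).

**Steps most likely to fail**

**Step 6.** Three processes threaten it.
- The iminium ion may be attacked at C5' instead of C3', which leads to the linear pyran.
- The condensation may be sluggish because the cinnamoyl group drains electron density from ring A.
- The hot amine salt may promote intramolecular oxa-Michael closure of the 2'-hydroxy enone.

The fallback moves ring formation to the acetophenone stage, so that the chalcone never meets the hot amine salt. It sets out from 5. Condensation with 9 under ethylenediammonium diacetate in hot xylene should give 1-(5-hydroxy-2,2-dimethyl-2H-chromen-6-yl)ethan-1-one F1. Claisen–Schmidt condensation of that ketone with aldehyde 4 (KOH, EtOH–H2O, rt) should give paratocarpin B 4-O-methoxymethyl ether F2. Brief treatment with methanolic HCl removes the single MOM group and rejoins the route at 11.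

**Step 1.** O-alkylation and a second C-alkylation compete with the wanted single ortho C-alkylation, and the bromide hydrolyses in water.

The fallback delivers the prenyl group by a sigmatropic shift instead of direct alkylation. It sets out from 1. O-alkylation with 3-chloro-3-methylbut-1-yne (CuCl2·2H2O cat., DBU, MeCN, 0 °C) should give 4-[(2-methylbut-3-yn-2-yl)oxy]benzaldehyde F3. Semihydrogenation (H2, Pd/CaCO3 poisoned with Pb(OAc)2, quinoline, EtOAc) should give 4-[(2-methylbut-3-en-2-yl)oxy]benzaldehyde F4. Heating in N,N-diethylaniline triggers an aromatic Claisen [3,3] rearrangement, which inverts the allyl unit, places a linear prenyl group at C3 only, and rejoins the route at 3.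

**Step 5.** Three acid-promoted processes may run at rates comparable with acetal cleavage.
- The neighbouring phenol may add to the prenyl alkene, closing a chroman.
- Methanol may add to the same alkene.
- The chalcone may isomerise to the flavanone.

The fallback replaces the acid-labile masks with allyl ethers that are removed under neutral conditions. It sets out from 3 and 5. Allyl bromide with K2CO3 in acetone should convert 3 into 4-(allyloxy)-3-(3-methylbut-2-en-1-yl)benzaldehyde F5, and 5 (one equivalent of bromide) into 1-[4-(allyloxy)-2-hydroxyphenyl]ethan-1-one F6. Claisen–Schmidt condensation of the two (KOH, EtOH–H2O, rt) should give (E)-4,4'-bis(allyloxy)-2'-hydroxy-3-prenylchalcone F7. Tsuji–Trost-type deallylation with the zerovalent palladium complex Pd(PPh3)4 and morpholine in THF at rt frees both phenols and rejoins the route at 8.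

**Further compounds**
F1 | step 6 | 1-(5-hydroxy-2,2-dimethyl-2H-chromen-6-yl)ethan-1-one | CC(=O)c1ccc2c(c1O)C=CC(C)(C)O2
F2 | step 6 | paratocarpin B 4-O-methoxymethyl ether, (E)-1-(5-hydroxy-2,2-dimethyl-2H-chromen-6-yl)-3-[4-(methoxymethoxy)-3-(3-methylbut-2-en-1-yl)phenyl]prop-2-en-1-one | CC(C)=CCc1cc(/C=C/C(=O)c2ccc3c(c2O)C=CC(C)(C)O3)ccc1OCOC
F3 | step 1 | 4-[(2-methylbut-3-yn-2-yl)oxy]benzaldehyde | C#CC(C)(C)Oc1ccc(C=O)cc1
F4 | step 1 | 4-[(2-methylbut-3-en-2-yl)oxy]benzaldehyde | C=CC(C)(C)Oc1ccc(C=O)cc1
F5 | step 5 | 4-(allyloxy)-3-(3-methylbut-2-en-1-yl)benzaldehyde | C=CCOc1ccc(C=O)cc1CC=C(C)C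
F6 | step 5 | 1-[4-(allyloxy)-2-hydroxyphenyl]ethan-1-one | CC(=O)c1ccc(OCC=C)cc1O
F7 | step 5 | (E)-4,4'-bis(allyloxy)-2'-hydroxy-3-prenylchalcone | CC(C)=CCc1cc(/C=C/C(=O)c2ccc(OCC=C)cc2O)ccc1OCC=C
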